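**Strategy**

Everything rests on making the benzene ring itself. Arene C3 (prenyl) and C4 (oxygen) come from a silyl ynol ether; C5, C6, C1 (acrylate) and C2 come from carbons 3 to 6 of a 2-pyrone that carries the methyl acrylate at its 5-position. In one operation an inverse-demand [4+2] cycloaddition and loss of CO2 form arene bonds C2–C3 and C4–C5, exploiting the fit between the ring's C1-acrylate, C3-prenyl, C4-oxygen pattern (oxygen para to C1) and the polarity of the two partners. The precursors are methyl (E)-3-(2-oxo-2H-pyran-5-yl)acrylate and the triisopropylsilyl ynol ether of 5-methylhex-4-en-1-yne; desilylation and acylation with (S)-3-acetoxybutanoic acid then give the target.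

Key step: step 5

Assumption: (S)-3-hydroxybutanoic acid is bought as the free acid; its C3 is the only stereocentre of the target and no step of the route breaks a bond to it.

**Route**

Step 1
Reactants: 1 coumalic acid
Product: 2 5-bromo-2H-pyran-2-one
Conditions: NBS (1.05 equiv), LiOAc, MeCN–H2O, rt
Reagents that add atoms: N-bromosuccinimide, O=C1CCC(=O)N1Br
Why: Hunsdiecker-type bromodecarboxylation, in which electrophilic bromine attacks the carboxylate-bearing C5 (the β-carbon of the ring enol ether) and CO2 is lost, is a known entry to this bromopyrone, and one equivalent of NBS limits further bromination at C3.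

Step 2
Reactants: 2 5-bromo-2H-pyran-2-one; 3 methyl acrylate
Product: 4 methyl (E)-3-(2-oxo-2H-pyran-5-yl)acrylate
Conditions: Pd(OAc)2 (5 mol %), P(o-tol)3 (10 mol %), Bu4NCl, NaHCO3, DMF, 70 °C
Reagents that add atoms: none
Why: Mizoroki–Heck reaction, in which zerovalent palladium inserts into the vinylic C5–Br bond and syn insertion of the acrylate followed by syn β-hydride elimination gives the E-enoate, while the weak bicarbonate base and moderate temperature should spare the lactone and keep the pyrone from reacting as a diene with the acrylate.

Step 3
Reactants: 5 4-methylpent-3-enoic acid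
Product: 6 ethyl 4-methylpent-3-enoate
Conditions: EtI, KHCO3, DMF, rt
Reagents that add atoms: iodoethane, CCI
Why: Carboxylate O-alkylation (SN2 on iodoethane) forms the ester without the acid catalysis that would lactonise this β,γ-unsaturated acid or move its alkene into conjugation.

Step 4
Reactants: 6 ethyl 4-methylpent-3-enoate
Product: 9 triisopropyl[(5-methylhex-4-en-1-yn-1-yl)oxy]silane, via dibromo enolate 7 (not isolated), via lithium ynolate 8 (not isolated)
Conditions: CH2Br2, lithium 2,2,6,6-tetramethylpiperidide, THF, −78 °C, then 6; LiN(SiMe3)2; n-BuLi, −78 °C → rt; iPr3SiOTf (2.2 equiv), −78 → 0 °C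
Reagents that add atoms: dibromomethane, BrCBr; triisopropylsilyl trifluoromethanesulfonate, CC(C)[Si](OS(=O)(=O)C(F)(F)F)(C(C)C)C(C)C
Why: Kowalski ester homologation, in which preformed dibromomethyllithium adds to the ester at −78 °C faster than it deprotonates the allylic α-position, the dibromo enolate 7 undergoes bromine–lithium exchange and 1,2-shift of the alkyl group to give ynolate 8, and the bulky silyl triflate traps 8 on oxygen as the isolable ynol silyl ether (the second equivalent caps the released ethoxide).

Step 5
Reactants: 4 methyl (E)-3-(2-oxo-2H-pyran-5-yl)acrylate; 9 triisopropyl[(5-methylhex-4-en-1-yn-1-yl)oxy]silane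
Product: 11 methyl (E)-3-[3-(3-methylbut-2-en-1-yl)-4-(triisopropylsilyloxy)phenyl]acrylate, via bridged lactone 10 (not isolated)
Conditions: AgNTf2 (10 mol %), 9 (1.3 equiv) added slowly, CH2Cl2, rt → 40 °C
Reagents that add atoms: none
Why: The closest known reaction type is the inverse-electron-demand Diels–Alder reaction of acceptor-substituted 2-pyrones with heteroatom-substituted alkynes followed by retro-[4+2] loss of CO2; AgNTf2 is the usual activator for siloxyalkynes and also acts as a Lewis acid on the pyrone carbonyl. The ynol ether carbon remote from oxygen is the nucleophile and should add to pyrone C6, which is the δ-carbon of the lactone dienoate and of the dienoate that runs through C5 into the acrylate, and the silyl ketenium carbon so formed is then captured by the dienolate at pyrone C3. This second bond closes the six-membered carbocycle (intramolecular addition of C3 to the digonal ketenium carbon, formally 6-exo-dig, overall a stepwise or strongly asynchronous [4+2] across C3 and C6) and gives bridged lactone 10. Cycloreversion of 10 expels CO2 and leaves the benzene ring at once, because the dienophile is an alkyne and neither elimination nor oxidation is needed; both bridgehead stereocentres of 10 are lost and the product has none. The step needs regioselectivity and site selectivity: the matched polarity (nucleophilic alkyne carbon to C6) puts oxygen para to the acrylate carbon and the prenyl group at C3, and C6 should be preferred over the acrylate β-carbon because only attack at C6 gives an anion delocalised into both the lactone carbonyl and the side-chain ester. The bulky triisopropylsilyl group keeps the ynol ether from rearranging to a silylketene and delivers the phenol in masked form.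

Step 6
Reactants: 11 methyl (E)-3-[3-(3-methylbut-2-en-1-yl)-4-(triisopropylsilyloxy)phenyl]acrylate
Product: 12 methyl (E)-3-[4-hydroxy-3-(3-methylbut-2-en-1-yl)phenyl]acrylate
Conditions: Bu4NF (1.1 equiv), AcOH (1.2 equiv), THF, 0 °C
Reagents that add atoms: none
Why: Fluoride-induced cleavage of the aryl silyl ether is fast at 0 °C, the acetic acid buffer protonates the phenoxide at once so that neither ester cleavage nor conjugate addition should follow, and the prenyl alkene is inert to fluoride.

Step 7
Reactants: 13 (S)-3-hydroxybutanoic acid
Product: 14 (S)-3-acetoxybutanoic acid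
Conditions: Ac2O (3 equiv), pyridine, DMAP (cat.), CH2Cl2, 0 °C → rt; then H2O, dilute HCl
Reagents that add atoms: acetic anhydride, CC(=O)OC(C)=O
Why: DMAP-catalysed O-acetylation of the secondary alcohol leaves the C–O bond of the stereocentre intact, so the (S) configuration is retained, and the aqueous acid work-up returns any mixed anhydride to the free acid.

Step 8
Reactants: 12 methyl (E)-3-[4-hydroxy-3-(3-methylbut-2-en-1-yl)phenyl]acrylate; 14 (S)-3-acetoxybutanoic acid
Product: 15 methyl (E)-3-[4-{[(3S)-3-acetoxybutanoyl]oxy}-3-(3-methylbut-2-en-1-yl)phenyl]acrylate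
Conditions: EDC·HCl (1.5 equiv), DMAP (0.1 equiv), CH2Cl2, 0 °C → rt
Reagents that add atoms: none
Why: Steglich esterification, in which the O-acylisourea of the acid is passed by catalytic DMAP to the phenol; the stereocentre is β to the carbonyl and is not touched, and low temperature with only catalytic base should suppress E1cB loss of acetate.

**Compound list**

1 | coumalic acid (2-oxo-2H-pyran-5-carboxylic acid) | O=C(O)C1=COC(=O)C=C1 | starting material
2 | 5-bromo-2H-pyran-2-one | O=C1C=CC(Br)=CO1 | intermediate
3 | methyl acrylate | C=CC(=O)OC | starting material
4 | methyl (E)-3-(2-oxo-2H-pyran-5-yl)acrylate | COC(=O)/C=C/C1=COC(=O)C=C1 | intermediate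
5 | 4-methylpent-3-enoic acid | CC(C)=CCC(=O)O | starting material
6 | ethyl 4-methylpent-3-enoate | CCOC(=O)CC=C(C)C | intermediate
7 | lithium 1,1-dibromo-5-methylhexa-1,4-dien-2-olate (dibromo enolate, formed in the flask) | CC(C)=CCC([O-])=C(Br)Br.[Li+] | intermediate
8 | lithium 5-methylhex-4-en-1-yn-1-olate (lithium ynolate, formed in the flask) | CC(C)=CCC#C[O-].[Li+] | intermediate
9 | triisopropyl[(5-methylhex-4-en-1-yn-1-yl)oxy]silane | CC(C)=CCC#CO[Si](C(C)C)(C(C)C)C(C)C | intermediate
10 | methyl (E)-3-[6-(3-methylbut-2-en-1-yl)-3-oxo-5-(triisopropylsilyloxy)-2-oxabicyclo[2.2.2]octa-5,7-dien-7-yl]acrylate (bridged lactone, racemic, formed in the flask) | COC(=O)/C=C/C1=CC2C(=O)OC1C(CC=C(C)C)=C2O[Si](C(C)C)(C(C)C)C(C)C | intermediate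
11 | methyl (E)-3-[3-(3-methylbut-2-en-1-yl)-4-(triisopropylsilyloxy)phenyl]acrylate | COC(=O)/C=C/c1ccc(O[Si](C(C)C)(C(C)C)C(C)C)c(CC=C(C)C)c1 | intermediate
12 | methyl (E)-3-[4-hydroxy-3-(3-methylbut-2-en-1-yl)phenyl]acrylate | COC(=O)/C=C/c1ccc(O)c(CC=C(C)C)c1 | intermediate
13 | (S)-3-hydroxybutanoic acid | O=C(O)C[C@H](C)O | starting material
14 | (S)-3-acetoxybutanoic acid | O=C(O)C[C@H](C)OC(C)=O | intermediate
15 | methyl (E)-3-[4-{[(3S)-3-acetoxybutanoyl]oxy}-3-(3-methylbut-2-en-1-yl)phenyl]acrylate | COC(=O)/C=C/c1ccc(OC(=O)C[C@H](C)OC(C)=O)c(CC=C(C)C)c1 | target

Total step count: 8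
Longest linear sequence: 5 steps (steps 1, 2, 5, 6, 8, or equally steps 3, 4, 5, 6, 8)

**Steps most likely to fail**

Step 5. The ynol ether may be consumed at the exocyclic acrylate alkene (silver-promoted [2+2], or ring closure through the diene made of pyrone C5=C6 and the side-chain alkene), or may rearrange by silyl migration before it reaches C6, so that little arene forms. The fallback gives up the pyrone and builds the phenol by classical arene chemistry. It sets out from methyl acrylate 3. Sodium 4-iodophenoxide (4-iodophenol, NaH) is alkylated with 1-bromo-3-methylbut-2-ene in toluene, where the tight ion pair favours ortho C-alkylation over O-alkylation, to give 4-iodo-2-(3-methylbut-2-en-1-yl)phenol F1. A Heck reaction of this iodide with 3 (Pd(OAc)2, P(o-tol)3, NaHCO3, DMF, 80 °C) should then give phenol 12, where the route is rejoined; steps 5 and 6 are bypassed.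

Step 4. Proton transfer from the doubly activated CH2 of 6 (allylic and α to the ester) to the carbenoid or amide base may outrun addition, with enolisation and migration of the alkene into conjugation. The fallback reaches the same ynolate by oxidation of a terminal alkyne. It sets out from ester 6. Reduction with i-Bu2AlH (CH2Cl2, −78 °C) should give 4-methylpent-3-enal F2. Corey–Fuchs olefination (CBr4, PPh3, CH2Cl2, 0 °C) should give 1,1-dibromo-5-methylhexa-1,4-diene F3. Treatment with n-BuLi (2 equiv, THF, −78 °C) should give lithium 5-methylhex-4-en-1-yn-1-ide F4 in the flask. Oxidation with lithium tert-butyl peroxide (t-BuOOH, LiN(SiMe3)2, −78 → 0 °C) converts it to ynolate 8, which is silylated as in step 4; the fallback comes back to the route at 8 and so at 9.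

Step 2. The bromopyrone or its product may be lost under Heck conditions by base-induced opening of the lactone, by slow oxidative addition at C5 with deposition of palladium metal, or by Diels–Alder reaction of the pyrone diene with excess acrylate at the temperature needed. The fallback is a base-free Stille coupling with purchased methyl (E)-3-(tributylstannyl)acrylate (Pd(PPh3)4, CuI, DMF, 50 °C), which brings in the E-alkene preformed. It sets out from 2, comes back at 4 and makes no new compound (F0).

**Further compounds**

F1 | step 5 | 4-iodo-2-(3-methylbut-2-en-1-yl)phenol | CC(C)=CCc1cc(I)ccc1O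
F2 | step 4 | 4-methylpent-3-enal | CC(C)=CCC=O
F3 | step 4 | 1,1-dibromo-5-methylhexa-1,4-diene | CC(C)=CCC=C(Br)Br
F4 | step 4 | lithium 5-methylhex-4-en-1-yn-1-ide | [Li+].[C-]#CCC=C(C)C
F0 | step 2 | none | none
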